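**Plan**
The retrosynthesis first removes the S–O bond of the 7-sulfate and the O-protecting groups, then cuts O1–C8a of ring C, then C2–C3 of the 1,3-diketone.
The enabling feature is that the C5 and C8 hydroxyls are para on ring A, so ring A is a hydroquinone. In its quinone, C8a (between the acyl-bearing C4a and the C8 carbonyl) is an acceptor carbon for the enol oxygen that becomes O1.
Forward: ring A comes from 1-(2,4,5-trihydroxyphenyl)ethanone with O7 masked as a MOM ether, and ring B from methyl 3,4-bis(benzyloxy)benzoate. A Claisen condensation joins them (C2–C3), and ring C then closes oxidatively (O1–C8a).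
Endgame: benzylation of O8, removal of MOM so that O7 is the only unchelated hydroxyl, sulfation, and hydrogenolysis of the three benzyl ethers.
The target has no stereocentre, so no stereochemistry has to be set.

Key step: step 3

Remark: 1 and 3 are taken as catalogue chemicals; the target is drawn as the free hydrogen sulfate, so 10 and 11 are written in that form, although both would be handled as pyridinium or sodium salts and 11 set free last on a cold H+-form sulfonic acid resin, because free aryl hydrogen sulfates hydrolyse on standing.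

Step 1
Reactants: 1 1-(2,4,5-trihydroxyphenyl)ethanone
Product: 2 1-[2,5-dihydroxy-4-(methoxymethoxy)phenyl]ethanone
Conditions: MOMCl (1.0 equiv), K2CO3 (1.0 equiv), acetone, 0 °C → rt, Ar
Reagents that add atoms: chloromethyl methyl ether (MOMCl), COCCl
Why: Williamson-type O-alkylation of the most acidic phenol: the 4-hydroxyl is para to the acetyl group, the 2-hydroxyl is locked in a hydrogen bond to the ketone and the 5-hydroxyl is meta and least acidic, so one equivalent of weak base and of chloride should give the 4-O-MOM ether.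

Step 2
Reactants: 2 1-[2,5-dihydroxy-4-(methoxymethoxy)phenyl]ethanone; 3 methyl 3,4-bis(benzyloxy)benzoate
Product: 4 1-[3,4-bis(benzyloxy)phenyl]-3-[2,5-dihydroxy-4-(methoxymethoxy)phenyl]propane-1,3-dione
Conditions: LiN(SiMe3)2 (4.5 equiv), THF, −78 → −10 °C; then 3, −78 °C → rt, Ar; quench into cold 1 M aq HCl to pH about 5
Reagents that add atoms: none
Why: Crossed Claisen condensation: the lithium trianion of 2 (two phenoxides and the methyl ketone enolate) attacks the non-enolisable ester 3 at carbon, deprotonation of the β-diketone by the excess base drives the equilibrium, and the phenoxides cannot be acylated irreversibly by an alkyl ester.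

Step 3
Reactants: 4 1-[3,4-bis(benzyloxy)phenyl]-3-[2,5-dihydroxy-4-(methoxymethoxy)phenyl]propane-1,3-dione
Product: 7 2-[3,4-bis(benzyloxy)phenyl]-5,8-dihydroxy-7-(methoxymethoxy)-4H-chromen-4-one, via acylquinone 5 (not isolated), via flavonequinone 6 (not isolated)
Conditions: Ag2O (3 equiv), anhydrous Na2SO4, CH2Cl2 (0.005 M), rt, dark, Ar; filter; then aq Na2S2O4, EtOAc, rt
Reagents that add atoms: none
Why: Proposed new method: Ag2O dehydrogenates the hydroquinone of 4 to acylquinone 5, whose ring carbon between the acyl-bearing carbon and the future C8 carbonyl (the later C8a) is the β-carbon of both the side-chain ketone and the ring carbonyl that used to be the ortho hydroxyl; the enol oxygen on the aryl-bearing carbon of the diketone adds to it, the ring proton is lost, and the adduct aromatises to the 5,8-dihydroxyflavone. The closest known reaction types are conjugate additions of oxygen, nitrogen and sulfur nucleophiles to C3 of 2-acyl-1,4-benzoquinones and oxidative cyclisations of hydroquinones by way of their quinones; closing a flavone with a β-diketone enol oxygen in this manner is the untested part. Ring C closes 6-endo-trig, O1 attacking a ring double bond that becomes part of the pyranone, and no stereocentre is created. The selectivity required is closure at C8a in preference to dehydrative closure through the ortho hydroxyl, which would lead to the 6-hydroxy-7-alkoxy isomer: acid-free oxidation converts that hydroxyl into a carbonyl first, 1,2-addition of the enol to this carbonyl is reversible and unproductive, and the tether reaches no other ring carbon. Carbon attack by the diketone is possible only between molecules and is held down by high dilution. Since the electron-rich product is oxidised further by Ag2O and by 5, the oxidant is used in excess to funnel everything into flavonequinone 6, and Na2S2O4 then reduces 6 to 7 and returns any uncyclised 5 to reusable 4.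

Step 4
Reactants: 7 2-[3,4-bis(benzyloxy)phenyl]-5,8-dihydroxy-7-(methoxymethoxy)-4H-chromen-4-one
Product: 8 8-(benzyloxy)-2-[3,4-bis(benzyloxy)phenyl]-5-hydroxy-7-(methoxymethoxy)-4H-chromen-4-one
Conditions: BnBr (1.1 equiv), K2CO3 (1.5 equiv), acetone, reflux, Ar
Reagents that add atoms: benzyl bromide, BrCc1ccccc1
Why: Williamson ether synthesis that is selective for the 8-hydroxyl because the 5-hydroxyl is tied up in a hydrogen bond to the C4 carbonyl and is not alkylated by carbonate in acetone; exclusion of air protects the hydroquinone.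

Step 5
Reactants: 8 8-(benzyloxy)-2-[3,4-bis(benzyloxy)phenyl]-5-hydroxy-7-(methoxymethoxy)-4H-chromen-4-one
Product: 9 8-(benzyloxy)-2-[3,4-bis(benzyloxy)phenyl]-5,7-dihydroxy-4H-chromen-4-one
Conditions: 3 M aq HCl, THF, 50 °C
Reagents that add atoms: none
Why: Acid-catalysed hydrolysis of the MOM acetal, under which benzyl ethers, the chelated phenol and the flavone core are stable, frees O7 as the only unchelated hydroxyl.

Step 6
Reactants: 9 8-(benzyloxy)-2-[3,4-bis(benzyloxy)phenyl]-5,7-dihydroxy-4H-chromen-4-one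
Product: 10 8-(benzyloxy)-2-[3,4-bis(benzyloxy)phenyl]-5-hydroxy-4-oxo-4H-chromen-7-yl hydrogen sulfate
Conditions: SO3·pyridine (3 equiv), pyridine, rt
Reagents that add atoms: sulfur trioxide–pyridine complex, O=S(=O)([O-])[n+]1ccccc1
Why: Phenol O-sulfation with the sulfur trioxide–pyridine complex takes place at the acidic, unchelated 7-hydroxyl, while the hydrogen-bonded 5-hydroxyl is known to stay untouched under such mild conditions.

Step 7
Reactants: 10 8-(benzyloxy)-2-[3,4-bis(benzyloxy)phenyl]-5-hydroxy-4-oxo-4H-chromen-7-yl hydrogen sulfate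
Product: 11 8-hydroxyluteolin 7-sulfate, that is 2-(3,4-dihydroxyphenyl)-5,8-dihydroxy-4-oxo-4H-chromen-7-yl hydrogen sulfate
Conditions: H2 (1 atm), 10% Pd/C, THF/MeOH, rt
Reagents that add atoms: none
Why: Catalytic hydrogenolysis of the three benzyl ethers over Pd/C, to which aryl sulfate monoesters are inert and under which the C2–C3 double bond of a flavone (a vinylogous ester) is reduced far more slowly than O-benzyl bonds are cleaved.

**Compound list**
1 | 1-(2,4,5-trihydroxyphenyl)ethanone | CC(=O)c1cc(O)c(O)cc1O | starting material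
2 | 1-[2,5-dihydroxy-4-(methoxymethoxy)phenyl]ethanone | CC(=O)c1cc(O)c(OCOC)cc1O | intermediate
3 | methyl 3,4-bis(benzyloxy)benzoate | COC(=O)c1ccc(OCc2ccccc2)c(OCc2ccccc2)c1 | starting material
4 | 1-[3,4-bis(benzyloxy)phenyl]-3-[2,5-dihydroxy-4-(methoxymethoxy)phenyl]propane-1,3-dione | COCOc1cc(O)c(C(=O)CC(=O)c2ccc(OCc3ccccc3)c(OCc3ccccc3)c2)cc1O | intermediate
5 | 2-{3-[3,4-bis(benzyloxy)phenyl]-3-oxopropanoyl}-5-(methoxymethoxy)cyclohexa-2,5-diene-1,4-dione | COCOC1=CC(=O)C(C(=O)CC(=O)c2ccc(OCc3ccccc3)c(OCc3ccccc3)c2)=CC1=O | intermediate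
6 | 2-[3,4-bis(benzyloxy)phenyl]-7-(methoxymethoxy)-4H-chromene-4,5,8-trione | COCOC1=CC(=O)C2=C(OC(=CC2=O)c2ccc(OCc3ccccc3)c(OCc3ccccc3)c2)C1=O | intermediate
7 | 2-[3,4-bis(benzyloxy)phenyl]-5,8-dihydroxy-7-(methoxymethoxy)-4H-chromen-4-one | COCOc1cc(O)c2c(=O)cc(-c3ccc(OCc4ccccc4)c(OCc4ccccc4)c3)oc2c1O | intermediate
8 | 8-(benzyloxy)-2-[3,4-bis(benzyloxy)phenyl]-5-hydroxy-7-(methoxymethoxy)-4H-chromen-4-one | COCOc1cc(O)c2c(=O)cc(-c3ccc(OCc4ccccc4)c(OCc4ccccc4)c3)oc2c1OCc1ccccc1 | intermediate
9 | 8-(benzyloxy)-2-[3,4-bis(benzyloxy)phenyl]-5,7-dihydroxy-4H-chromen-4-one | Oc1cc(O)c2c(=O)cc(-c3ccc(OCc4ccccc4)c(OCc4ccccc4)c3)oc2c1OCc1ccccc1 | intermediate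
10 | 8-(benzyloxy)-2-[3,4-bis(benzyloxy)phenyl]-5-hydroxy-4-oxo-4H-chromen-7-yl hydrogen sulfate | O=S(=O)(O)Oc1cc(O)c2c(=O)cc(-c3ccc(OCc4ccccc4)c(OCc4ccccc4)c3)oc2c1OCc1ccccc1 | intermediate
11 | 8-hydroxyluteolin 7-sulfate, 2-(3,4-dihydroxyphenyl)-5,8-dihydroxy-4-oxo-4H-chromen-7-yl hydrogen sulfate | O=c1cc(-c2ccc(O)c(O)c2)oc2c(O)c(OS(=O)(=O)O)cc(O)c12 | target

**Step count**
Total steps: 7. Longest linear sequence: 7 steps (1 to 11); ester 3 enters at step 2.

**Steps most likely to fail**

Step 3. The enol oxygen may add too slowly to the acylquinone, so that intermolecular carbon addition and oligomerisation of the quinone take over, or the quinone ether may be hydrolysed during the long oxidation. The fallback uses only known reactions. It sets out from ester 3 and comes back at 7.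
- Claisen condensation of 3 with the lithium tetra-anion of commercial 1-(2,4,6-trihydroxyphenyl)ethanone (LiN(SiMe3)2, THF) should give 1-[3,4-bis(benzyloxy)phenyl]-3-(2,4,6-trihydroxyphenyl)propane-1,3-dione F1.
- Classical acid-catalysed cyclodehydration (warm AcOH with a trace of H2SO4) should close ring C to 2-[3,4-bis(benzyloxy)phenyl]-5,7-dihydroxy-4H-chromen-4-one F2.
- Elbs persulfate oxidation (K2S2O8, aq KOH/pyridine) should place oxygen on C8, para to the 5-hydroxyl, as 2-[3,4-bis(benzyloxy)phenyl]-5,7-dihydroxy-4-oxo-4H-chromen-8-yl hydrogen sulfate F3.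
- Hydrolysis of F3 in hot dilute HCl with Na2SO3 should give 2-[3,4-bis(benzyloxy)phenyl]-5,7,8-trihydroxy-4H-chromen-4-one F4.
- Monoalkylation of the most acidic 7-hydroxyl of F4 (MOMCl, one equivalent of K2CO3, acetone) should then deliver 7.

Step 1. Alkylation may fail to discriminate between the 4- and 5-hydroxyls or may run on to the bis-ether. The fallback sets out from 1 and comes back at 2, and it inverts the order of protection.
- The trianion of 1 (NaH, 3 equiv, DMSO, Ar) should react with one equivalent of BnBr at its most basic oxygen, the 5-oxygen meta to the acetyl group, to give 1-[5-(benzyloxy)-2,4-dihydroxyphenyl]ethanone F5.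
- MOMCl/K2CO3 can then reach only the 4-hydroxyl, the 2-hydroxyl being chelated, and should give 1-[5-(benzyloxy)-2-hydroxy-4-(methoxymethoxy)phenyl]ethanone F6.
- Hydrogenolysis (H2, 10% Pd/C, EtOAc) should remove the benzyl group and return 2.

Step 7. Hydrogenation may reach the C2–C3 double bond, or the sulfate may be lost by acid-promoted hydrolysis during debenzylation and isolation. The fallback sets out from 9 and comes back at 11, carrying the sulfate as a neutral diester and avoiding hydrogen.
- 9 with 2,2,2-trichloroethyl chlorosulfate (Et3N, DMAP, THF) should give 8-(benzyloxy)-2-[3,4-bis(benzyloxy)phenyl]-5-hydroxy-4-oxo-4H-chromen-7-yl 2,2,2-trichloroethyl sulfate F7.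
- BCl3 with pentamethylbenzene in CH2Cl2 at −78 °C should cleave the three benzyl ethers to 2-(3,4-dihydroxyphenyl)-5,8-dihydroxy-4-oxo-4H-chromen-7-yl 2,2,2-trichloroethyl sulfate F8.
- Zn with HCO2NH4 in MeOH at rt should remove the trichloroethyl group under neutral conditions and give 11.

**Further compounds**
F1 | step 3 | 1-[3,4-bis(benzyloxy)phenyl]-3-(2,4,6-trihydroxyphenyl)propane-1,3-dione | O=C(CC(=O)c1c(O)cc(O)cc1O)c1ccc(OCc2ccccc2)c(OCc2ccccc2)c1
F2 | step 3 | 2-[3,4-bis(benzyloxy)phenyl]-5,7-dihydroxy-4H-chromen-4-one | O=c1cc(-c2ccc(OCc3ccccc3)c(OCc3ccccc3)c2)oc2cc(O)cc(O)c12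
F3 | step 3 | 2-[3,4-bis(benzyloxy)phenyl]-5,7-dihydroxy-4-oxo-4H-chromen-8-yl hydrogen sulfate | O=c1cc(-c2ccc(OCc3ccccc3)c(OCc3ccccc3)c2)oc2c(OS(=O)(=O)O)c(O)cc(O)c12
F4 | step 3 | 2-[3,4-bis(benzyloxy)phenyl]-5,7,8-trihydroxy-4H-chromen-4-one | O=c1cc(-c2ccc(OCc3ccccc3)c(OCc3ccccc3)c2)oc2c(O)c(O)cc(O)c12
F5 | step 1 | 1-[5-(benzyloxy)-2,4-dihydroxyphenyl]ethanone | CC(=O)c1cc(OCc2ccccc2)c(O)cc1O
F6 | step 1 | 1-[5-(benzyloxy)-2-hydroxy-4-(methoxymethoxy)phenyl]ethanone | CC(=O)c1cc(OCc2ccccc2)c(OCOC)cc1O
F7 | step 7 | 8-(benzyloxy)-2-[3,4-bis(benzyloxy)phenyl]-5-hydroxy-4-oxo-4H-chromen-7-yl 2,2,2-trichloroethyl sulfate | O=S(=O)(OCC(Cl)(Cl)Cl)Oc1cc(O)c2c(=O)cc(-c3ccc(OCc4ccccc4)c(OCc4ccccc4)c3)oc2c1OCc1ccccc1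
F8 | step 7 | 2-(3,4-dihydroxyphenyl)-5,8-dihydroxy-4-oxo-4H-chromen-7-yl 2,2,2-trichloroethyl sulfate | O=S(=O)(OCC(Cl)(Cl)Cl)Oc1cc(O)c2c(=O)cc(-c3ccc(O)c(O)c3)oc2c1O
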